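## Structural features

Labels used throughout: ring A carries C7 at A1, the biaryl bond at A2 and oxygen at A3 and A5; ring D carries C8 at D1, C10 at D2, oxygen at D4 and the biaryl bond at D6; ring B is bonded to C8 at B1 and to C9 at B2, carries oxygen at B4 and B5, and B6–H lies next to B1; ring C is the 3,4-dioxygenated phenyl group on C9; C7 and C10 are the two methylene groups.

Compound 21 is a heptaphenol in which four benzene rings (resorcinol ring A, fused catechol ring B, pendant catechol ring C, monophenol ring D) are held together by four sp3 carbons. These form two carbocycles, a 9,10-dihydrophenanthrene ring (A1, A2, D6, D1, C8, C7) and a dibenzosuberane ring (C8, B1, B2, C9, C10, D2, D1), which share the C8–D1 bond. The only stereocentres are C8 (R) and C9 (S); they are not neighbours but stand 1,4 to each other across B1–B2, with H8 and H9 cis. The catechol and resorcinol rings are sensitive to air, C8–H and C9–H are doubly benzylic, and C8 is para to the D4 hydroxyl, so the C8–B1 bond can ionise under strong acid. The real difficulty is that no functional group is left near either stereocentre, so two remote all-carbon stereocentres on a seven-membered ring must be set without a handle, and the hindered A2–D6 biaryl bond must be made where two C–H bonds are within reach. The key step uses the fact that rings B and C are the same 3,4-dioxygenated aryl group on C9, differing only by the B1–C8 bond, and that C8 is para to the D4 hydroxyl. A prochiral bis-aryl methine at C9 facing a para-quinone methide at C8 therefore yields both stereocentres when the C8–B1 bond closes.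

## Logic of the disconnections

21 to 20. The seven phenolic O–H bonds are traced back to aryl O–CH3 bonds. The oxidation-prone polyphenol is handled only once, at the end, and every earlier intermediate is a robust ether. The forward step must cleave seven ethers without ionising the C8–B1 bond.

20 to 19. The A2–D6 biaryl bond is cut, leaving bromine at A2 and hydrogen at D6. This removes the dihydrophenanthrene ring and leaves a dibenzosuberane with a benzyl side chain. The forward arylation must choose D6–H over B6–H, which is also six atoms away from A2, and needs the ring D oxygen capped so that no phenoxide can divert the aryl–palladium species to D1.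

19 to 18. The D4 O–CH3 bond is cut. Ring D must be a free phenol in the key step but an ether in the arylation, and a methyl group is the cap that leaves with the other six at the end. The forward step is a simple O-alkylation that must not touch C8–H.

18 to 16 (through 17). The C8–B1 bond is cut, which opens the seven-membered ring and removes both stereocentres at once. The precursor 16 is achiral, with two identical aryl groups on C9 and a stilbene that can be protonated to the quinone methide 17. The forward step must select one enantiotopic aryl group and one face of C8, protonate at C7 and not at C8, and outrun intermolecular alkylation and hydride transfer from C9–H.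

16 to 15. The phenolic O–H is traced back to an O–Si bond. A silyl ether is the one protecting group that survives carbanions and is then removed by fluoride without acid, so no racemic cyclisation can occur before the chiral acid is present.

15 to 11 and 13. The C7=C8 double bond is cut by a phosphonate olefination into a ring D aldehyde and a ring A phosphonate. This is the convergent junction of the route; the alkene geometry need not be controlled strictly because C8 becomes planar again in 17.

13 to 12. The A2–Br bond is cut. The bromine serves twice: it blocks and deactivates the electron-rich ring A during the key step and is the handle for the biaryl bond. The forward bromination must go to A2 and not to the carbon between the two methoxy groups.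

11 to 8. The D1–CHO bond is cut back to D1–Br. Carrying the aldehyde carbon as an aryl bromide lets ring D pass through radical bromination and carbanion alkylation, which a free aldehyde would not survive. The forward exchange–formylation must be faster than proton transfer from C9–H.

8 to 3 and 6. The C9–C10 bond is cut into a symmetrical diarylmethyl anion and a benzylic bromide. Because C9 carries two identical aryl groups, the nucleophile is a single achiral species and one C–C bond builds the whole 2,2-diarylethyl unit. The forward step needs deprotonation at the diarylmethane carbon and not on the rings.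

6 to 5 to 4. The C10–Br bond and then the O–Si bond are cut, leading to a commercial bromocresol. The forward bromination must be benzylic and not nuclear, which the silyl ether and a non-polar medium favour.

3 to 1 and 2. One aryl–CH2 bond is cut, giving two commercial building blocks. The forward benzylation must stop at the diarylmethane, which a large excess of 1 secures.

## Other disconnections considered

Alternative 1: Three bonds of ring B are cut (B1–B2, B3–B4, B5–B6), so that ring B and the seven-membered ring arise together from the diyne A1 and the bis(boryl)alkyne A2 in a cobalt-mediated [2+2+2] cyclotrimerisation giving A3. Oxidation of the two C–B bonds and demethylation would then lead to 21.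
- In its favour: the two ring B oxygens are placed without any ortho/para question, which equals the chosen plan. The A2–D6 biaryl exists before ring B does, so the choice between D6–H and B6–H of step 11 never arises, and on that point the alternative is better. No cation is formed next to C9–H, so hydride transfer is excluded, which is also better. Cyclotrimerisation is a known reaction class, so on precedent its key step is less speculative than step 9.
- Against it here: the annulation creates no stereocentre. C8 and C9 must both be installed beforehand in A1 as propargylic, benzylic centres that are 1,4-related across a flexible chain and prone to propargyl–allenyl isomerisation. Five atoms separate the two alkynes, so the closure forms a seven-membered ring, where diyne cyclotrimerisation is far less dependable than for five- and six-membered rings. The hindered internal alkyne A2 must also compete with self-trimerisation of two terminal alkynes.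
- Comparison: structurally it solves the regiochemistry of ring B and the biaryl bond well but leaves the stereochemical problem untouched. Mechanistically it trades a cation cyclisation for a metallacycle of unfavourable size. In step count it is clearly longer, since A1 needs the dihydrophenanthrene and two separate asymmetric events before the key step and two oxidations after it.

Alternative 2: Both bonds from the seven-membered ring to ring B are cut (C8–B1 and C9–B2). Deprotonated A4 adds through C8 to the aryne A5, the aryl anion closes onto the C9 ketone, and the four-membered ring fragments, so the five-membered ring of A4 becomes the seven-membered ring of A6.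
- In its favour: aryne insertion into the C–C bond of a β-keto ester is a known reaction type, so the key step needs no new method, which is better than the chosen plan. The aryne is symmetrical, so there is no regiochemical issue (equal). The bromine already sits at D6, so the biaryl site is fixed by a halide and not by a C–H choice (better). No carbocation is involved.
- Against it here: A6 contains neither stereocentre; C8 is racemic and epimerisable (α to the ester and doubly benzylic) and C9 is a ketone. After the key step, ring C must be added to C9 and the tertiary hydroxyl removed with control of C9. The ester carbon must become C7 and ring A must be attached through two bonds. Absolute configuration still needs a separate asymmetric step or a resolution. The bromine at D6 crowds the nucleophilic carbon of A4, and 2-indanone keto esters are strongly enolised and air-sensitive.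
- Comparison: structurally it builds the ring but not its stereochemistry, whereas step 9 makes the ring and both stereocentres in one bond formation. Mechanistically it is the more robust ring construction. In step count it is markedly longer after the key step.

Alternative 3: Two bonds of ring A are cut (A1–A6 and A4–A5). The malonate A8 adds to the β-carbon A1 of the enone A7, the acetyl methyl group condenses with one ester, and the ring so formed is decarboxylated and dehydrogenated to the resorcinol ring of A9.
- In its favour: ring A is grown onto D6, so there is no biaryl coupling, no bromide and no site question; on that point the alternative is better than the chosen plan. Ring A arrives with free hydroxyls beside five methyl ethers, and the chemistry is classical carbonyl condensation.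
- Against it here: this is only an end-game. A7 already contains the seven-membered ring and both stereocentres, so the central problem is moved upstream without an answer. The basic conditions act on an enone whose γ-carbon is C7 next to the stereocentre C8, so dienolate formation and double-bond migration threaten C8. The final oxidation must aromatise ring A while sparing the C7–C8 unit of the dihydronaphthalene, which an oxidant can also dehydrogenate with loss of C8.
- Comparison: structurally it avoids the hindered biaryl bond; mechanistically it sets no stereocentre and adds a chemoselectivity problem in the oxidation. In step count it cannot be shorter, because A7 is no easier to make than 19 and a demethylation still follows.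

Key step: step 9

Assumption: the sense of induction of the chiral acid cannot be predicted with confidence; one calibration run settles which enantiomer of the catalyst favours 18.

Assumption: diethyl (3,5-dimethoxybenzyl)phosphonate 12 and 4-bromo-3-methylphenol 4 are taken as commercial materials.

## Route

Step 1
Reactants: 1 1,2-dimethoxybenzene; 2 (3,4-dimethoxyphenyl)methanol
Product: 3 bis(3,4-dimethoxyphenyl)methane
Conditions: 1 (8 equiv), FeCl3 (5 mol%), CH2Cl2, rt, slow addition of 2
Reagents that add atoms: none
Why: Friedel–Crafts benzylation; the benzylic cation from 2 attacks 1 para to a methoxy group, and slow addition of 2 into a large excess of 1 suppresses self-condensation of 2 and further benzylation of 3.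

Step 2
Reactants: 4 4-bromo-3-methylphenol
Product: 5 (4-bromo-3-methylphenoxy)tri(propan-2-yl)silane
Conditions: TIPSCl, imidazole, DMF, rt
Reagents that add atoms: chlorotri(propan-2-yl)silane, CC(C)[Si](Cl)(C(C)C)C(C)C
Why: Standard silyl ether formation; the bulky silyl ether should withstand the radical bromination, the carbanion alkylation, the halogen–lithium exchange and the olefination base, and later leaves with fluoride without acid.

Step 3
Reactants: 5 (4-bromo-3-methylphenoxy)tri(propan-2-yl)silane
Product: 6 [4-bromo-3-(bromomethyl)phenoxy]tri(propan-2-yl)silane
Conditions: NBS (1.05 equiv), AIBN (5 mol%), PhCF3, 85 °C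
Reagents that add atoms: N-bromosuccinimide, O=C1CCC(=O)N1Br
Why: Wohl–Ziegler benzylic bromination; the silyl ether is a weaker donor than an alkyl ether and the non-polar medium disfavours ionic ring bromination, while the aryl bromide stands in for the later aldehyde, which would not survive a radical bromination.

Step 4
Reactants: 3 bis(3,4-dimethoxyphenyl)methane; 6 [4-bromo-3-(bromomethyl)phenoxy]tri(propan-2-yl)silane
Product: 8 {4-bromo-3-[2,2-bis(3,4-dimethoxyphenyl)ethyl]phenoxy}tri(propan-2-yl)silane, via lithiated diarylmethane 7 (not isolated)
Conditions: 3 (1.1 equiv), n-BuLi (1.05 equiv), THF, 0 °C → rt, 1 h; then 6, −78 → 0 °C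
Reagents that add atoms: none
Why: Benzylic lithiation of a diarylmethane followed by SN2 alkylation; the doubly benzylic C–H is the most acidic site of 3 and brief warming lets any ring-lithiated material equilibrate to 7, which attacks the primary benzylic bromide and does not exchange with the aryl bromide.

Step 5
Reactants: 8 {4-bromo-3-[2,2-bis(3,4-dimethoxyphenyl)ethyl]phenoxy}tri(propan-2-yl)silane
Product: 11 2-[2,2-bis(3,4-dimethoxyphenyl)ethyl]-4-{[tri(propan-2-yl)silyl]oxy}benzaldehyde, via aryllithium 9 (not isolated), via lithium hemiaminal alkoxide 10 (not isolated)
Conditions: n-BuLi (1.05 equiv), THF, −78 °C, 15 min; DMF (3 equiv), −78 → 0 °C; then H2O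
Reagents that add atoms: N,N-dimethylformamide, CN(C)C=O
Why: Bromine–lithium exchange followed by Bouveault formylation; exchange at −78 °C should outrun deprotonation of C9–H, and 10 keeps the aldehyde masked against over-addition until the aqueous quench.

Step 6
Reactants: 12 diethyl [(3,5-dimethoxyphenyl)methyl]phosphonate
Product: 13 diethyl [(2-bromo-3,5-dimethoxyphenyl)methyl]phosphonate
Conditions: NBS (1.05 equiv), MeCN, 0 °C → rt
Reagents that add atoms: N-bromosuccinimide, O=C1CCC(=O)N1Br
Why: Electrophilic aromatic bromination; A2 (ortho to one methoxy group and para to the other) should be attacked in preference to the more crowded carbon between the two methoxy groups, as is usual for 3,5-dimethoxybenzyl derivatives.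

Step 7
Reactants: 13 diethyl [(2-bromo-3,5-dimethoxyphenyl)methyl]phosphonate; 11 2-[2,2-bis(3,4-dimethoxyphenyl)ethyl]-4-{[tri(propan-2-yl)silyl]oxy}benzaldehyde
Product: 15 {4-[(E)-2-(2-bromo-3,5-dimethoxyphenyl)ethenyl]-3-[2,2-bis(3,4-dimethoxyphenyl)ethyl]phenoxy}tri(propan-2-yl)silane, via sodium phosphonate carbanion 14 (not isolated)
Conditions: 13 (1.2 equiv), NaH, THF, 0 °C; then 11, 0 °C → rt
Reagents that add atoms: none
Why: Horner–Wadsworth–Emmons olefination of an aryl aldehyde with a benzylic phosphonate anion should give the (E)-stilbene; the alkene geometry is in any case erased when C8 becomes the quinone methide carbon.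

Step 8
Reactants: 15 {4-[(E)-2-(2-bromo-3,5-dimethoxyphenyl)ethenyl]-3-[2,2-bis(3,4-dimethoxyphenyl)ethyl]phenoxy}tri(propan-2-yl)silane
Product: 16 4-[(E)-2-(2-bromo-3,5-dimethoxyphenyl)ethenyl]-3-[2,2-bis(3,4-dimethoxyphenyl)ethyl]phenol
Conditions: TBAF (1.1 equiv), AcOH (1.1 equiv), THF, 0 °C, dark
Reagents that add atoms: none
Why: Fluoride cleavage of the aryl silyl ether; the acetic acid buffer avoids a free phenoxide and is far too weak to protonate the stilbene, so no racemic cyclisation can precede the chiral acid.

Step 9
Reactants: 16 4-[(E)-2-(2-bromo-3,5-dimethoxyphenyl)ethenyl]-3-[2,2-bis(3,4-dimethoxyphenyl)ethyl]phenol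
Product: 18 (5S,10S)-5-[(2-bromo-3,5-dimethoxyphenyl)methyl]-10-(3,4-dimethoxyphenyl)-7,8-dimethoxy-10,11-dihydro-5H-dibenzo[a,d][7]annulen-2-ol (annulene C5 is C8 and C10 is C9; H8 and H9 cis), via para-quinone methide 17 (not isolated)
Conditions: 3,3'-bis(2,4,6-triisopropylphenyl)-1,1'-binaphthyl-2,2'-diyl N-triflylphosphoramide (10 mol%, enantiomer chosen for the 5S,10S product), 4 Å MS, PhCF3 (0.01 M), 0 °C → rt, dark
Reagents that add atoms: none
Why: Proposed new method: the acid C-protonates the stilbene at C7 (only this regiochemistry places the cation para to the D4 hydroxyl, since the ring A methoxy groups are meta to C7), giving the O-protonated quinone methide 17 as a contact ion pair held by the D4 O–H···anion hydrogen bond, and one aryl group on C9 then attacks C8 through its carbon para to a methoxy group and rearomatises; the closest known reaction type is the chiral phosphoric acid catalysed addition of electron-rich arenes to para-quinone methides generated in the flask from para-hydroxybenzyl alcohols or para-hydroxystyrenes, which has not been run as an intramolecular desymmetrisation of a diarylmethine. The seven-membered ring closes in a 7-endo-trig Friedel–Crafts mode, the C8=D1 bond of 17 lying inside the new ring. C9 becomes stereogenic through the choice between its two enantiotopic aryl groups and C8 through the choice of face of the planar quinone methide carbon; both choices are made in the same C–C bond formation under the control of the chiral anion bound at the D4 hydroxyl. The relative configuration should come from the substrate: 17 carries the C7 benzyl group syn to D6–H, and in the closing ring C9–H is expected to lie in the plane of the attacking aryl group (least allylic strain) with the spectator aryl group pointing away from ring D, which places H8 and H9 cis as in 21. Attack para and not ortho to methoxy is secured by the crowding of the carbon between C9 and the methoxy group. The ring A bromine blocks one activated carbon of the only other electron-rich ring and deactivates the rest, and high dilution disfavours intermolecular alkylation. The N-triflyl phosphoramide is chosen over the parent phosphoric acid because a 1,2-diarylethene is harder to protonate than the 1,1-disubstituted hydroxystyrenes of the precedent.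

Step 10
Reactants: 18 (5S,10S)-5-[(2-bromo-3,5-dimethoxyphenyl)methyl]-10-(3,4-dimethoxyphenyl)-7,8-dimethoxy-10,11-dihydro-5H-dibenzo[a,d][7]annulen-2-ol
Product: 19 (5S,10S)-5-[(2-bromo-3,5-dimethoxyphenyl)methyl]-10-(3,4-dimethoxyphenyl)-2,7,8-trimethoxy-10,11-dihydro-5H-dibenzo[a,d][7]annulene
Conditions: MeI (3 equiv), K2CO3, acetone, 50 °C
Reagents that add atoms: iodomethane, CI
Why: Williamson ether synthesis; capping the D4 hydroxyl prevents phenoxide-type C-arylation at D1 (a dearomatising spirocyclisation) and phenoxide binding to palladium in step 11, and carbonate is too weak a base to touch C8–H or C9–H.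

Step 11
Reactants: 19 (5S,10S)-5-[(2-bromo-3,5-dimethoxyphenyl)methyl]-10-(3,4-dimethoxyphenyl)-2,7,8-trimethoxy-10,11-dihydro-5H-dibenzo[a,d][7]annulene
Product: 20 hepta-O-methyl ether of 21 (A2 bonded to D6; 8R,9S; H8 and H9 cis)
Conditions: Pd(OAc)2 (5 mol%), PCy3·HBF4 (10 mol%), PivOH (30 mol%), K2CO3 (2 equiv), DMA, 120 °C
Reagents that add atoms: none
Why: Intramolecular direct arylation by concerted metalation–deprotonation, closing a six-membered ring; of the two C–H bonds within reach, D6–H is unhindered whereas B6–H is flanked by the B5 methoxy group and would lead to a biaryl with methoxy groups on both bay carbons, so closure onto ring D should prevail. No stereocentre is touched; the C8 descriptor changes from S to R only because D1 now outranks B1.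

Step 12
Reactants: 20 hepta-O-methyl ether of 21
Product: 21 CNP0306974.1, the (8R,9S)-heptaphenol with hydroxyls at A3, A5, B4, B5, D4 and at the 3- and 4-positions of ring C (H8 and H9 cis)
Conditions: BBr3 (14 equiv), CH2Cl2, −78 → 0 °C, argon; then MeOH, H2O
Reagents that add atoms: none
Why: Lewis acid mediated cleavage of aryl methyl ethers (bromide attacks the methyl group of the boron-bound ether), driven to completion by excess reagent; low temperature and an oxygen-free work-up should protect the catechols and keep the C8–B1 bond from ionising.

## Compound list

1 | 1,2-dimethoxybenzene | COc1ccccc1OC | starting material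
2 | (3,4-dimethoxyphenyl)methanol | COc1ccc(CO)cc1OC | starting material
3 | bis(3,4-dimethoxyphenyl)methane | COc1ccc(Cc2ccc(OC)c(OC)c2)cc1OC | intermediate
4 | 4-bromo-3-methylphenol | Cc1cc(O)ccc1Br | starting material
5 | (4-bromo-3-methylphenoxy)tri(propan-2-yl)silane | Cc1cc(O[Si](C(C)C)(C(C)C)C(C)C)ccc1Br | intermediate
6 | [4-bromo-3-(bromomethyl)phenoxy]tri(propan-2-yl)silane | BrCc1cc(O[Si](C(C)C)(C(C)C)C(C)C)ccc1Br | intermediate
7 | [bis(3,4-dimethoxyphenyl)methyl]lithium (formed in the flask) | [Li]C(c1ccc(OC)c(OC)c1)c1ccc(OC)c(OC)c1 | intermediate
8 | {4-bromo-3-[2,2-bis(3,4-dimethoxyphenyl)ethyl]phenoxy}tri(propan-2-yl)silane | COc1ccc(cc1OC)C(Cc1cc(O[Si](C(C)C)(C(C)C)C(C)C)ccc1Br)c1ccc(OC)c(OC)c1 | intermediate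
9 | (2-[2,2-bis(3,4-dimethoxyphenyl)ethyl]-4-{[tri(propan-2-yl)silyl]oxy}phenyl)lithium (formed in the flask) | [Li]c1ccc(O[Si](C(C)C)(C(C)C)C(C)C)cc1CC(c1ccc(OC)c(OC)c1)c1ccc(OC)c(OC)c1 | intermediate
10 | lithium (dimethylamino)(2-[2,2-bis(3,4-dimethoxyphenyl)ethyl]-4-{[tri(propan-2-yl)silyl]oxy}phenyl)methanolate, racemic (formed in the flask) | [Li]OC(N(C)C)c1ccc(O[Si](C(C)C)(C(C)C)C(C)C)cc1CC(c1ccc(OC)c(OC)c1)c1ccc(OC)c(OC)c1 | intermediate
11 | 2-[2,2-bis(3,4-dimethoxyphenyl)ethyl]-4-{[tri(propan-2-yl)silyl]oxy}benzaldehyde | O=Cc1ccc(O[Si](C(C)C)(C(C)C)C(C)C)cc1CC(c1ccc(OC)c(OC)c1)c1ccc(OC)c(OC)c1 | intermediate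
12 | diethyl [(3,5-dimethoxyphenyl)methyl]phosphonate | CCOP(=O)(Cc1cc(OC)cc(OC)c1)OCC | starting material
13 | diethyl [(2-bromo-3,5-dimethoxyphenyl)methyl]phosphonate | CCOP(=O)(Cc1cc(OC)cc(OC)c1Br)OCC | intermediate
14 | sodium salt of the carbanion of 13 (formed in the flask) | [Na]C(c1cc(OC)cc(OC)c1Br)P(=O)(OCC)OCC | intermediate
15 | {4-[(E)-2-(2-bromo-3,5-dimethoxyphenyl)ethenyl]-3-[2,2-bis(3,4-dimethoxyphenyl)ethyl]phenoxy}tri(propan-2-yl)silane | COc1cc(OC)c(Br)c(c1)/C=C/c1ccc(O[Si](C(C)C)(C(C)C)C(C)C)cc1CC(c1ccc(OC)c(OC)c1)c1ccc(OC)c(OC)c1 | intermediate
16 | 4-[(E)-2-(2-bromo-3,5-dimethoxyphenyl)ethenyl]-3-[2,2-bis(3,4-dimethoxyphenyl)ethyl]phenol | COc1cc(OC)c(Br)c(c1)/C=C/c1ccc(O)cc1CC(c1ccc(OC)c(OC)c1)c1ccc(OC)c(OC)c1 | intermediate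
17 | 4-[2-(2-bromo-3,5-dimethoxyphenyl)ethylidene]-3-[2,2-bis(3,4-dimethoxyphenyl)ethyl]cyclohexa-2,5-dien-1-one, C7 syn to D6 (formed in the flask, present as its O-protonated ion pair) | COc1cc(OC)c(Br)c(c1)C/C=C1\C=CC(=O)C=C1CC(c1ccc(OC)c(OC)c1)c1ccc(OC)c(OC)c1 | intermediate
18 | (5S,10S)-5-[(2-bromo-3,5-dimethoxyphenyl)methyl]-10-(3,4-dimethoxyphenyl)-7,8-dimethoxy-10,11-dihydro-5H-dibenzo[a,d][7]annulen-2-ol | COc1cc(OC)c(Br)c(c1)C[C@@H]1c2cc(OC)c(OC)cc2[C@H](c2ccc(OC)c(OC)c2)Cc2cc(O)ccc21 | intermediate
19 | (5S,10S)-5-[(2-bromo-3,5-dimethoxyphenyl)methyl]-10-(3,4-dimethoxyphenyl)-2,7,8-trimethoxy-10,11-dihydro-5H-dibenzo[a,d][7]annulene | COc1cc(OC)c(Br)c(c1)C[C@@H]1c2cc(OC)c(OC)cc2[C@H](c2ccc(OC)c(OC)c2)Cc2cc(OC)ccc21 | intermediate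
20 | hepta-O-methyl ether of 21 (8R,9S; A2 bonded to D6) | COc1cc(OC)c2c(c1)C[C@@H]1c3cc(OC)c(OC)cc3[C@H](c3ccc(OC)c(OC)c3)Cc3cc(OC)cc-2c31 | intermediate
21 | CNP0306974.1, (8R,9S)-heptaphenol (H8 and H9 cis) | Oc1cc(O)c2c(c1)C[C@@H]1c3cc(O)c(O)cc3[C@H](c3ccc(O)c(O)c3)Cc3cc(O)cc-2c31 | target

## Step count and least certain steps

Total steps: 12. Longest linear sequence: 10 steps (steps 2, 3, 4, 5, 7, 8, 9, 10, 11 and 12, from 4 to 21); steps 1 and 6 are side branches.

**Step 9 (key step).**
- What may go wrong: most likely poor discrimination between the two enantiotopic aryl groups and between the two faces of C8. The chiral anion is anchored only at the D4 oxygen, para to the reacting carbon, and the attacking arene offers no hydrogen-bond donor, so selectivity rests on ion pairing alone. A second threat is a 1,5-hydride transfer from C9–H to the cationic C8, which would give the well-stabilised bis-aryl cation at C9 and, after proton loss, an isomerised alkene in place of the ring. Protonation of the stilbene may also be slow.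
- Fallback (known chemistry): the fallback sets out from 16. Closure with an achiral strong acid (TfOH, 10 mol%, HFIP/CH2Cl2, −20 °C), an acid-promoted Friedel–Crafts cyclisation of a hydroxystilbene onto a dimethoxyphenyl ring of the kind established in oligostilbene chemistry, should give the racemic cis-dibenzosuberane phenol F1 after removal of any trans isomer on silica. Preparative chromatography on a chiral stationary phase then separates 18 from its (5R,10R) enantiomer F2, and the route is rejoined at 18.

**Step 4.**
- What may go wrong: ring lithiation of 3 ortho to a methoxy group competing with deprotonation at the diarylmethane carbon, and single-electron transfer between 7 and 6 leading to homo-coupling of both partners.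
- Fallback: this reverses the polarity and sets out from 6. Zinc insertion (Zn dust, LiCl, THF) gives the benzylic zinc bromide F3. Its addition to 3,4-dimethoxybenzaldehyde in the presence of MgCl2 gives the racemic carbinol 2-(2-bromo-5-{[tri(propan-2-yl)silyl]oxy}phenyl)-1-(3,4-dimethoxyphenyl)ethan-1-ol F4. Friedel–Crafts alkylation of 1 (excess) with F4 under FeCl3 catalysis in CH2Cl2 introduces the second aryl group para to a methoxy group and rejoins the route at 8.

**Step 5.**
- What may go wrong: proton transfer from C9–H to the aryllithium 9 through a six-membered transition state before the formamide is added, which would return debrominated material and a diarylmethyl anion.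
- Fallback: this avoids any carbanion and sets out from 8. Palladium-catalysed reductive carbonylation of the aryl bromide (Pd(OAc)2, di(1-adamantyl)-n-butylphosphine, CO/H2, TMEDA, toluene, 100 °C) should deliver 11 directly, where the route is rejoined; no new compound is made on the way.

**Step 11.**
- What may go wrong: arylation of the ring B C–H bond B6–H in competition with D6–H, since both lie six atoms from A2. Reduction of the C–Br bond is also possible if oxidative addition into the doubly ortho-substituted bromide or the metalation step is slow.
- Fallback: this makes the site choice structural and sets out from 18, replacing steps 10 and 11.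
  - Iodination of the phenol ortho to the hydroxyl at the less hindered carbon D5 (I2, morpholine, CH2Cl2, 0 °C; the methyl ethers do not react under these conditions) gives the D5-iodo phenol F5.
  - O-Methylation (MeI, K2CO3, acetone) gives the D5-iodo methyl ether F6.
  - A Catellani reaction (Pd(OAc)2, tri(2-furyl)phosphine, norbornene, K2CO3, benzyl alcohol, DMF, 105 °C) then starts by oxidative addition of the D5–I bond to zerovalent palladium. The norbornene relay can metalate only D6, the other ortho carbon being D4. The tethered ring A bromide adds to the palladacycle and the A2–D6 bond forms. After loss of norbornene the D5–palladium bond is reduced by benzyl alcohol.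
  - The route is rejoined at 20.

## Further compounds

F1 | step 9 | racemic cis-5-[(2-bromo-3,5-dimethoxyphenyl)methyl]-10-(3,4-dimethoxyphenyl)-7,8-dimethoxy-10,11-dihydro-5H-dibenzo[a,d][7]annulen-2-ol (racemate of 18 and F2) | COc1cc(OC)c(Br)c(c1)CC1c2cc(OC)c(OC)cc2C(c2ccc(OC)c(OC)c2)Cc2cc(O)ccc21
F2 | step 9 | (5R,10R)-5-[(2-bromo-3,5-dimethoxyphenyl)methyl]-10-(3,4-dimethoxyphenyl)-7,8-dimethoxy-10,11-dihydro-5H-dibenzo[a,d][7]annulen-2-ol (enantiomer of 18) | COc1cc(OC)c(Br)c(c1)C[C@H]1c2cc(OC)c(OC)cc2[C@@H](c2ccc(OC)c(OC)c2)Cc2cc(O)ccc21
F3 | step 4 | bromo[(2-bromo-5-{[tri(propan-2-yl)silyl]oxy}phenyl)methyl]zinc | Br[Zn]Cc1cc(O[Si](C(C)C)(C(C)C)C(C)C)ccc1Br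
F4 | step 4 | racemic 2-(2-bromo-5-{[tri(propan-2-yl)silyl]oxy}phenyl)-1-(3,4-dimethoxyphenyl)ethan-1-ol | COc1ccc(cc1OC)C(O)Cc1cc(O[Si](C(C)C)(C(C)C)C(C)C)ccc1Br
F0 | step 5 | none | none
F5 | step 11 | (5S,10S)-5-[(2-bromo-3,5-dimethoxyphenyl)methyl]-10-(3,4-dimethoxyphenyl)-3-iodo-7,8-dimethoxy-10,11-dihydro-5H-dibenzo[a,d][7]annulen-2-ol (18 with iodine at D5) | COc1cc(OC)c(Br)c(c1)C[C@@H]1c2cc(OC)c(OC)cc2[C@H](c2ccc(OC)c(OC)c2)Cc2cc(O)c(I)cc21
F6 | step 11 | (5S,10S)-5-[(2-bromo-3,5-dimethoxyphenyl)methyl]-10-(3,4-dimethoxyphenyl)-3-iodo-2,7,8-trimethoxy-10,11-dihydro-5H-dibenzo[a,d][7]annulene (methyl ether of F5) | COc1cc(OC)c(Br)c(c1)C[C@@H]1c2cc(OC)c(OC)cc2[C@H](c2ccc(OC)c(OC)c2)Cc2cc(OC)c(I)cc21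
A1 | alternative 1 | dihydrophenanthrene diyne: ethynyl on C8, D2 carrying CH2–C9H(ethynyl)(3,4-dimethoxyphenyl), methoxy at A3, A5 and D4, C8 and C9 configured as needed for 21 | COc1cc(OC)c2c(c1)C[C@H](C#C)c1c(C[C@H](C#C)c3ccc(OC)c(OC)c3)cc(OC)cc-21
A2 | alternative 1 | 1,2-bis(4,4,5,5-tetramethyl-1,3,2-dioxaborolan-2-yl)ethyne | CC1(C)OB(OC1(C)C)C#CB1OC(C)(C)C(C)(C)O1
A3 | alternative 1 | 20 with pinacolatoboryl groups in place of the B4 and B5 methoxy groups | COc1cc(OC)c2c(c1)C[C@@H]1c3cc(B4OC(C)(C)C(C)(C)O4)c(B4OC(C)(C)C(C)(C)O4)cc3[C@H](c3ccc(OC)c(OC)c3)Cc3cc(OC)cc-2c31
A4 | alternative 2 | methyl 7-bromo-5-methoxy-2-oxo-2,3-dihydro-1H-indene-1-carboxylate (racemic) | COC(=O)C1C(=O)Cc2cc(OC)cc(Br)c12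
A5 | alternative 2 | 4,5-dimethoxybenzyne (1,2-didehydro-4,5-dimethoxybenzene) | COC1=CC#CC=C1OC
A6 | alternative 2 | racemic dibenzosuberane keto ester: methoxycarbonyl on C8, ketone at C9, methoxy at B4, B5 and D4, bromine at D6 | COC(=O)C1c2cc(OC)c(OC)cc2C(=O)Cc2cc(OC)cc(Br)c12
A7 | alternative 3 | tetracyclic enone: ring D fused to a dihydronaphthalene ring (D6, A2, A1, C7, C8, D1) with an acetyl group on A2 and an A1=A2 double bond; seven-membered ring, rings B and C and stereocentres as in 20 | CC(=O)C1=CC[C@@H]2c3cc(OC)c(OC)cc3[C@H](c3ccc(OC)c(OC)c3)Cc3cc(OC)cc1c32
A8 | alternative 3 | dimethyl propanedioate | COC(=O)CC(=O)OC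
A9 | alternative 3 | 21 as its pentamethyl ether (methoxy at B4, B5, D4 and on ring C; free hydroxyls at A3 and A5) | Oc1cc(O)c2c(c1)C[C@@H]1c3cc(OC)c(OC)cc3[C@H](c3ccc(OC)c(OC)c3)Cc3cc(OC)cc-2c31
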